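**Strategy.** The cyclohexene ring is numbered C1 (stereocentre carrying the aryl-CH2), C2(Me)=C3H, C4H2, C5H2, C6Me2 and is disconnected at C4–C5. The key step exploits two features: C4 is the allylic terminus of the C2=C3 double bond, and C5 lies next to the quaternary C6. An Ireland–Claisen ring contraction of a six-membered vinyl lactone, used as a temporary ring, joins C4 to C5, closes the carbocycle and places the trisubstituted alkene regiospecifically in one operation. Its precursor is a 6-vinyl-4,4,6-trimethyl δ-lactone that already carries the C1 stereocentre (Evans alkylation); the extra carboxyl on C5 is then excised and the ring is joined to the flavonol by Negishi coupling.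

Key step: step 6

Assumption: 1 is taken as a catalogue compound (it is also the methanolysis product of 3,3-dimethylglutaric anhydride); the carbinol carbon of 9–11 and the carboxyl-bearing carbon of 12–14 are left as epimer mixtures because both centres are destroyed later, so their SMILES leave them undefined.

Step 1
Reactants: 1 5-methoxy-3,3-dimethyl-5-oxopentanoic acid (monomethyl 3,3-dimethylglutarate); 2 (4R)-4-benzyl-1,3-oxazolidin-2-one
Product: 4 methyl 5-[(4R)-4-benzyl-2-oxo-1,3-oxazolidin-3-yl]-3,3-dimethyl-5-oxopentanoate, via mixed pivalic anhydride 3 (not isolated)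
Conditions: PivCl, Et3N, THF, −20 °C; then 2, LiCl, −20 → 23 °C
Reagents that add atoms: none
Why: Mixed-anhydride N-acylation of the oxazolidinone, in which the nucleophile attacks the CH2–C(=O) carbonyl of 3 rather than the far more hindered pivaloyl carbonyl; no stereocentre is formed.

Step 2
Reactants: 4
Product: 6 methyl (4R)-5-[(4R)-4-benzyl-2-oxo-1,3-oxazolidin-3-yl]-3,3-dimethyl-5-oxo-4-[(phenylsulfanyl)methyl]pentanoate, via chlorotitanium Z-enolate 5 (not isolated)
Conditions: TiCl4, i-Pr2NEt, CH2Cl2, 0 °C; then PhSCH2Cl, 0 → 23 °C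
Reagents that add atoms: chloromethyl phenyl sulfide, ClCSc1ccccc1
Why: Evans titanium-enolate alkylation: soft enolisation gives only the chelated Z-enolate of the imide (the methyl ester is not enolised), and the thionium ion from PhSCH2Cl adds to the face opposite the benzyl group, which sets the future ring stereocentre C1 and installs the PhS group as a latent handle for the later carbon–metal bond.

Step 3
Reactants: 6
Product: 7 methyl (4S)-5-(ethylsulfanyl)-3,3-dimethyl-5-oxo-4-[(phenylsulfanyl)methyl]pentanoate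
Conditions: EtSH, n-BuLi, THF, 0 °C
Reagents that add atoms: ethanethiol (used as LiSEt), CCS
Why: Thiolate transacylation of the N-acyl oxazolidinone at the exocyclic carbonyl gives the thioester without enolising the α-centre or touching the methyl ester, and returns the auxiliary.

Step 4
Reactants: 7
Product: 8 methyl (4R)-3,3-dimethyl-5-oxo-4-[(phenylsulfanyl)methyl]hexanoate
Conditions: Me2CuLi (from MeLi, CuI), Et2O, −78 → −40 °C
Reagents that add atoms: lithium dimethylcuprate, [Li+].C[Cu-]C
Why: Acyl substitution of a thioester by a Gilman cuprate stops at the methyl ketone and, being non-basic, leaves the methyl ester and the α-stereocentre untouched.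

Step 5
Reactants: 8
Product: 10 (5R)-6-ethenyl-4,4,6-trimethyl-5-[(phenylsulfanyl)methyl]oxan-2-one (both epimers at the carbinol carbon), via hydroxy ester 9 (not isolated)
Conditions: CH2=CHMgBr, LaCl3·2LiCl (30 mol %), THF, −78 → 23 °C
Reagents that add atoms: vinylmagnesium bromide, C=C[Mg]Br
Why: Lanthanide-assisted Grignard 1,2-addition to the hindered ketone suppresses enolisation, and the tertiary alkoxide of 9 then closes onto the methyl ester (lactonisation helped by the gem-dimethyl group); the new carbinol centre forms as a mixture that need not be controlled because it becomes sp2 in step 6.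

Step 6
Reactants: 10
Product: 13 (3S)-2,2,4-trimethyl-3-[(phenylsulfanyl)methyl]cyclohex-4-ene-1-carboxylic acid (epimers at the carboxyl-bearing carbon), via silyl ketene acetal 11 (not isolated), via trimethylsilyl ester 12 (not isolated)
Conditions: LDA, THF, −78 °C; TMSCl–Et3N, −78 → 23 °C; PhMe, 105 °C; then cold 1 M HCl
Reagents that add atoms: none
Why: LDA removes a proton from the only enolisable CH2 of 10 (the future C5) and O-silylation gives the cyclic ketene acetal 11, an allyl vinyl ether whose ring C–O bond is the allylic bond; on heating, a concerted Ireland–Claisen [3,3]-sigmatropic shift joins the ketene-acetal carbon to the vinyl terminus (C4–C5) as that C–O bond breaks, so the lactone contracts to the carbocycle and the double bond is transposed to C2=C3, the only place it can appear. The closest known reaction type is the ester-enolate Claisen ring contraction of vinyl-substituted lactones to cycloalkene carboxylic acids. The six-membered carbocycle is closed in a suprafacial sigmatropic mode through a boat-like, bicyclo[2.2.2]-type transition state with the vinyl group pseudo-axial, not by a polar exo or endo attack. The only new stereocentre, the carboxyl-bearing C5, is fixed by chirality transfer from the carbinol carbon through that boat and is irrelevant because step 7 turns it into CH2, while C1 is a spectator without an acidic hydrogen. The step needs O- rather than C-silylation and rearrangement ahead of ionisation of the tertiary allylic C–O bond, which the single α-CH2, the TMSCl–Et3N in-situ quench and the non-polar solvent should secure; the ring itself enforces the cis alkene.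

Step 7
Reactants: 13
Product: 15 phenyl [(1R)-2,6,6-trimethylcyclohex-2-en-1-yl]methyl sulfide, via Barton ester 14 (not isolated)
Conditions: 2-mercaptopyridine N-oxide, DCC, DMAP (cat.), CH2Cl2, 0 → 23 °C, dark; then t-BuSH, hν (tungsten lamp), 23 °C
Reagents that add atoms: none
Why: Barton reductive decarboxylation: photolysis of the thiohydroxamate ester gives the secondary C5 radical, which the thiol reduces faster than a homoallyl radical can rearrange, so the auxiliary carboxyl and its stereocentre are erased and C5 becomes CH2.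

Step 8
Reactants: 15
Product: 17 (6R)-6-(iodomethyl)-1,5,5-trimethylcyclohex-1-ene, via alkyllithium 16 (not isolated)
Conditions: lithium 4,4'-di-tert-butylbiphenylide (LiDBB), THF, −78 °C; then inverse addition to I2, THF, −78 °C
Reagents that add atoms: iodine, II
Why: Reductive lithiation of an alkyl phenyl sulfide cleaves the alkyl C–S bond by two fast electron transfers to give the primary alkyllithium without touching the isolated alkene or the β-stereocentre, and iodinolysis converts it into the primary iodide.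

Step 9
Reactants: 18 kaempferol
Product: 19 5-hydroxy-3,7-bis(methoxymethoxy)-2-[4-(methoxymethoxy)phenyl]-4H-chromen-4-one
Conditions: MOMCl (3.3 equiv), i-Pr2NEt, DMF, 0 → 23 °C
Reagents that add atoms: chloromethyl methyl ether, COCCl
Why: Williamson-type O-alkylation of the three more acidic hydroxyls; the 5-OH is strongly chelated to the C4 carbonyl and should stay free.

Step 10
Reactants: 19
Product: 20 5-hydroxy-6-iodo-3,7-bis(methoxymethoxy)-2-[4-(methoxymethoxy)phenyl]-4H-chromen-4-one
Conditions: BnNMe3·ICl2, CaCO3, CH2Cl2–MeOH, 23 °C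
Reagents that add atoms: benzyltrimethylammonium dichloroiodate, C[N+](C)(C)Cc1ccccc1.Cl[I-]Cl
Why: Electrophilic aromatic iodination under buffered conditions is directed ortho to the free, chelated 5-OH, so ring A of the flavonol is iodinated at C6 and not at C8.

Step 11
Reactants: 20
Product: 21 6-iodo-3,5,7-tris(methoxymethoxy)-2-[4-(methoxymethoxy)phenyl]-4H-chromen-4-one
Conditions: NaH, MOMCl, DMF, 0 → 23 °C
Reagents that add atoms: chloromethyl methyl ether, COCCl
Why: O-alkylation of the sodium phenoxide caps the last acidic hydrogen so that the organozinc reagent is not protonated in step 12.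

Step 12
Reactants: 17 (6R)-6-(iodomethyl)-1,5,5-trimethylcyclohex-1-ene; 21 6-iodo-3,5,7-tris(methoxymethoxy)-2-[4-(methoxymethoxy)phenyl]-4H-chromen-4-one
Product: 23 3,5,7-tris(methoxymethoxy)-2-[4-(methoxymethoxy)phenyl]-6-{[(1R)-2,6,6-trimethylcyclohex-2-en-1-yl]methyl}-4H-chromen-4-one, via alkylzinc iodide 22 (not isolated)
Conditions: 17, Zn, LiCl, THF, 40 °C; then 21, Pd(OAc)2 (5 mol %), SPhos (10 mol %), THF–NMP, 50 °C
Reagents that add atoms: none
Why: Negishi sp3–sp2 cross-coupling: zinc insertion into the primary iodide does not disturb the β-stereocentre, and the bulky electron-rich biarylphosphine should promote oxidative addition to the hindered aryl iodide and reductive elimination ahead of β-hydride elimination.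

Step 13
Reactants: 23
Product: 24 Ugonin G, 3,5,7-trihydroxy-2-(4-hydroxyphenyl)-6-{[(1R)-2,6,6-trimethylcyclohex-2-en-1-yl]methyl}-4H-chromen-4-one
Conditions: 3 M aq. HCl, MeOH, 50 °C
Reagents that add atoms: none
Why: Acid-catalysed acetal cleavage of the four MOM ethers in methanol should free the phenols under conditions that leave the trisubstituted alkene and the stereocentre untouched.

**Compound list**

1 | 5-methoxy-3,3-dimethyl-5-oxopentanoic acid (monomethyl 3,3-dimethylglutarate) | COC(=O)CC(C)(C)CC(=O)O | starting material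
2 | (4R)-4-benzyl-1,3-oxazolidin-2-one | O=C1N[C@H](Cc2ccccc2)CO1 | starting material
3 | mixed anhydride of 1 with pivalic acid | COC(=O)CC(C)(C)CC(=O)OC(=O)C(C)(C)C | intermediate
4 | methyl 5-[(4R)-4-benzyl-2-oxo-1,3-oxazolidin-3-yl]-3,3-dimethyl-5-oxopentanoate | COC(=O)CC(C)(C)CC(=O)N1C(=O)OC[C@H]1Cc1ccccc1 | intermediate
5 | trichlorotitanium (Z)-enolate of 4 | COC(=O)CC(C)(C)/C=C(\O[Ti](Cl)(Cl)Cl)N1C(=O)OC[C@H]1Cc1ccccc1 | intermediate
6 | methyl (4R)-5-[(4R)-4-benzyl-2-oxo-1,3-oxazolidin-3-yl]-3,3-dimethyl-5-oxo-4-[(phenylsulfanyl)methyl]pentanoate | COC(=O)CC(C)(C)[C@H](C(=O)N1C(=O)OC[C@H]1Cc1ccccc1)CSc1ccccc1 | intermediate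
7 | methyl (4S)-5-(ethylsulfanyl)-3,3-dimethyl-5-oxo-4-[(phenylsulfanyl)methyl]pentanoate | COC(=O)CC(C)(C)[C@H](C(=O)SCC)CSc1ccccc1 | intermediate
8 | methyl (4R)-3,3-dimethyl-5-oxo-4-[(phenylsulfanyl)methyl]hexanoate | COC(=O)CC(C)(C)[C@H](C(C)=O)CSc1ccccc1 | intermediate
9 | methyl (4R)-5-hydroxy-3,3,5-trimethyl-4-[(phenylsulfanyl)methyl]hept-6-enoate (epimers at the carbinol carbon; formed as its magnesium alkoxide) | COC(=O)CC(C)(C)[C@H](C(C)(O)C=C)CSc1ccccc1 | intermediate
10 | (5R)-6-ethenyl-4,4,6-trimethyl-5-[(phenylsulfanyl)methyl]oxan-2-one (epimers at the carbinol carbon) | O=C1CC(C)(C)[C@H](C(C)(C=C)O1)CSc1ccccc1 | intermediate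
11 | {[(3R)-2-ethenyl-2,4,4-trimethyl-3-[(phenylsulfanyl)methyl]-3,4-dihydro-2H-pyran-6-yl]oxy}trimethylsilane | C[Si](C)(C)OC1=CC(C)(C)[C@H](C(C)(C=C)O1)CSc1ccccc1 | intermediate
12 | trimethylsilyl (3S)-2,2,4-trimethyl-3-[(phenylsulfanyl)methyl]cyclohex-4-ene-1-carboxylate | C[Si](C)(C)OC(=O)C1C(C)(C)[C@H](C(C)=CC1)CSc1ccccc1 | intermediate
13 | (3S)-2,2,4-trimethyl-3-[(phenylsulfanyl)methyl]cyclohex-4-ene-1-carboxylic acid | OC(=O)C1C(C)(C)[C@H](C(C)=CC1)CSc1ccccc1 | intermediate
14 | 2-thioxopyridin-1(2H)-yl (3S)-2,2,4-trimethyl-3-[(phenylsulfanyl)methyl]cyclohex-4-ene-1-carboxylate (Barton ester) | S=c1ccccn1OC(=O)C1C(C)(C)[C@H](C(C)=CC1)CSc1ccccc1 | intermediate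
15 | phenyl [(1R)-2,6,6-trimethylcyclohex-2-en-1-yl]methyl sulfide | CC1=CCCC(C)(C)[C@H]1CSc1ccccc1 | intermediate
16 | {[(1R)-2,6,6-trimethylcyclohex-2-en-1-yl]methyl}lithium | CC1=CCCC(C)(C)[C@H]1C[Li] | intermediate
17 | (6R)-6-(iodomethyl)-1,5,5-trimethylcyclohex-1-ene | CC1=CCCC(C)(C)[C@H]1CI | intermediate
18 | kaempferol, 3,5,7-trihydroxy-2-(4-hydroxyphenyl)-4H-chromen-4-one | Oc1ccc(cc1)-c1oc2cc(O)cc(O)c2c(=O)c1O | starting material
19 | 5-hydroxy-3,7-bis(methoxymethoxy)-2-[4-(methoxymethoxy)phenyl]-4H-chromen-4-one | COCOc1ccc(cc1)-c1oc2cc(OCOC)cc(O)c2c(=O)c1OCOC | intermediate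
20 | 5-hydroxy-6-iodo-3,7-bis(methoxymethoxy)-2-[4-(methoxymethoxy)phenyl]-4H-chromen-4-one | COCOc1ccc(cc1)-c1oc2cc(OCOC)c(I)c(O)c2c(=O)c1OCOC | intermediate
21 | 6-iodo-3,5,7-tris(methoxymethoxy)-2-[4-(methoxymethoxy)phenyl]-4H-chromen-4-one | COCOc1ccc(cc1)-c1oc2cc(OCOC)c(I)c(OCOC)c2c(=O)c1OCOC | intermediate
22 | iodo{[(1R)-2,6,6-trimethylcyclohex-2-en-1-yl]methyl}zinc | CC1=CCCC(C)(C)[C@H]1C[Zn]I | intermediate
23 | 3,5,7-tris(methoxymethoxy)-2-[4-(methoxymethoxy)phenyl]-6-{[(1R)-2,6,6-trimethylcyclohex-2-en-1-yl]methyl}-4H-chromen-4-one | CC1=CCCC(C)(C)[C@H]1Cc1c(OCOC)cc2oc(-c3ccc(OCOC)cc3)c(OCOC)c(=O)c2c1OCOC | intermediate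
24 | Ugonin G | CC1=CCCC(C)(C)[C@H]1Cc1c(O)cc2oc(-c3ccc(O)cc3)c(O)c(=O)c2c1O | target

**Step count.** Total: 13 steps. Longest linear sequence: 10 steps (steps 1–8, 12 and 13, from 1 to 24); the flavonol branch (steps 9–11) joins at step 12.

**Steps most likely to fail**

1. Step 6. What may go wrong: C-silylation or fragmentation of the lactone enolate, or a boat transition state so crowded by the neighbouring quaternary carbon that ionisation of the tertiary allylic C–O bond and elimination outrun the [3,3] shift. Fallback (sets out from 2, returns at 15): the same C4–C5 bond is closed by olefin metathesis instead. Compound 2 is acylated with 3,3-dimethylpent-4-enoic acid F1 (PivCl, Et3N, LiCl) to the imide F2; TiCl4/i-Pr2NEt and PhSCH2Cl give the alkylated imide F3; Me(MeO)NH·HCl/AlMe3 gives the Weinreb amide F4; allylmagnesium bromide at −78 °C gives the allyl ketone F5; ring-closing metathesis with the second-generation Grubbs catalyst gives the cyclohexenone F6, in which C4=C5 is the new bond; diimide (TsNHNH2, NaOAc) gives the saturated ketone F7; KN(SiMe3)2/PhNTf2 gives the less substituted enol triflate F8; Me2CuLi replaces the triflate by methyl and delivers 15.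

2. Step 12. What may go wrong: slow oxidative addition and transmetalation at the doubly ortho-substituted C–I bond, so that protodezincation or β-hydride elimination consumes the zinc reagent. Fallback (sets out from 17, returns at 23): a B-alkyl Suzuki–Miyaura coupling replaces the zinc reagent. Iodine–lithium exchange on 17 (t-BuLi, Et2O, −78 °C) and capture with B-methoxy-9-BBN give the lithium borinate F9, which is coupled with 21 using PdCl2(dppf), K3PO4, DMF–H2O, 50 °C.

3. Step 13. What may go wrong: acid-promoted addition of the 5- or 7-hydroxyl to the ring alkene (chromane formation) or alkene migration during acetal cleavage. Fallback (sets out from 18, returns at 24): the phenols are carried as silyl ethers that fluoride removes without acid. TBSCl/imidazole in DMF converts 18 into the tris(tert-butyldimethylsilyl) ether F10; BnNMe3·ICl2/CaCO3 gives the 6-iodide F11; the free 5-OH is turned into its sodium salt (NaH) and coupled with 22 as in step 12 to give the silyl-protected coupling product F12; Bu4NF/AcOH in THF at 0 °C gives 24.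

**Further compounds**

F1 | step 6 | 3,3-dimethylpent-4-enoic acid | C=CC(C)(C)CC(=O)O
F2 | step 6 | (4R)-4-benzyl-3-(3,3-dimethylpent-4-enoyl)-1,3-oxazolidin-2-one | C=CC(C)(C)CC(=O)N1C(=O)OC[C@H]1Cc1ccccc1
F3 | step 6 | (4R)-4-benzyl-3-{(2R)-3,3-dimethyl-2-[(phenylsulfanyl)methyl]pent-4-enoyl}-1,3-oxazolidin-2-one | C=CC(C)(C)[C@H](C(=O)N1C(=O)OC[C@H]1Cc1ccccc1)CSc1ccccc1
F4 | step 6 | (2R)-N-methoxy-N,3,3-trimethyl-2-[(phenylsulfanyl)methyl]pent-4-enamide | C=CC(C)(C)[C@H](C(=O)N(C)OC)CSc1ccccc1
F5 | step 6 | (5R)-6,6-dimethyl-5-[(phenylsulfanyl)methyl]octa-1,7-dien-4-one | C=CC(C)(C)[C@H](C(=O)CC=C)CSc1ccccc1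
F6 | step 6 | (6R)-5,5-dimethyl-6-[(phenylsulfanyl)methyl]cyclohex-3-en-1-one | O=C1CC=CC(C)(C)[C@H]1CSc1ccccc1
F7 | step 6 | (2R)-3,3-dimethyl-2-[(phenylsulfanyl)methyl]cyclohexan-1-one | O=C1CCCC(C)(C)[C@H]1CSc1ccccc1
F8 | step 6 | (6R)-5,5-dimethyl-6-[(phenylsulfanyl)methyl]cyclohex-1-en-1-yl trifluoromethanesulfonate | O=S(=O)(OC1=CCCC(C)(C)[C@H]1CSc1ccccc1)C(F)(F)F
F9 | step 12 | lithium 9-methoxy-9-{[(1R)-2,6,6-trimethylcyclohex-2-en-1-yl]methyl}-9-borabicyclo[3.3.1]nonan-9-uide | [Li+].CO[B-]1(C[C@H]2C(C)=CCCC2(C)C)C2CCCC1CCC2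
F10 | step 13 | 3,7-bis[(tert-butyldimethylsilyl)oxy]-2-{4-[(tert-butyldimethylsilyl)oxy]phenyl}-5-hydroxy-4H-chromen-4-one | CC(C)(C)[Si](C)(C)Oc1ccc(cc1)-c1oc2cc(O[Si](C)(C)C(C)(C)C)cc(O)c2c(=O)c1O[Si](C)(C)C(C)(C)C
F11 | step 13 | 3,7-bis[(tert-butyldimethylsilyl)oxy]-2-{4-[(tert-butyldimethylsilyl)oxy]phenyl}-5-hydroxy-6-iodo-4H-chromen-4-one | CC(C)(C)[Si](C)(C)Oc1ccc(cc1)-c1oc2cc(O[Si](C)(C)C(C)(C)C)c(I)c(O)c2c(=O)c1O[Si](C)(C)C(C)(C)C
F12 | step 13 | 3,7-bis[(tert-butyldimethylsilyl)oxy]-2-{4-[(tert-butyldimethylsilyl)oxy]phenyl}-5-hydroxy-6-{[(1R)-2,6,6-trimethylcyclohex-2-en-1-yl]methyl}-4H-chromen-4-one | CC1=CCCC(C)(C)[C@H]1Cc1c(O[Si](C)(C)C(C)(C)C)cc2oc(-c3ccc(O[Si](C)(C)C(C)(C)C)cc3)c(O[Si](C)(C)C(C)(C)C)c(=O)c2c1O
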